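At 32 h the north run had a leftover of 67.7% of its charge that was not product, and yet over the last 13.0 h product had grown by 2.00% of the charge, so I wanted to know what flattened the curve.

| flask | starting material | product | time |
|---|---|---|---|
| north | 0.300 M |  |  |
| south-west | 0.120 M |  |  |
| south | 0.900 M |  |  |
| north-east | 0.300 M | 0.150 M |  |
| north-west | 1.50 M |  | 32 h |

| run | time / h | [product] / M |
|---|---|---|
| north run | 1.3 | 0.017 |
| north run | 2.2 | 0.024 |
| north run | 3.7 | 0.036 |
| north run | 6.4 | 0.053 |
| north run | 11 | 0.069 |
| north run | 19 | 0.091 |
| north run | 32 | 0.097 |
| south-west run | 1.3 | 0.002 |
| south-west run | 2.2 | 0 |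
| south-west run | 3.7 | 0.012 |
| south-west run | 6.4 | 0.021 |
| south-west run | 11 | 0.028 |
| south-west run | 19 | 0.037 |
| south-west run | 32 | 0.042 |
| south run | 1.3 | 0.038 |
| south run | 2.2 | 0.068 |
| south run | 3.7 | 0.104 |
| south run | 6.4 | 0.164 |
| south run | 11 | 0.221 |
| south run | 19 | 0.274 |
| south run | 32 | 0.309 |
| north-east run | 1.3 | 0.162 |
| north-east run | 2.2 | 0.171 |
| north-east run | 3.7 | 0.188 |
| north-east run | 6.4 | 0.199 |
| north-east run | 11 | 0.228 |
| north-east run | 19 | 0.239 |
| north-east run | 32 | 0.250 |

(each reading ± 0.003 M)

- Overall: starting material -> product.
- Constant volume, constant temperature.
- An order is taken over about fifteen percent of the charge, up and down.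

1. order of the initial rate in [starting material], near the charge of the north run, the rate being that where two percent of its starting material are product (one fixed amount of product, the same in the runs compared)
2. product in the north-west run at 32 h, as a share of the starting material charged

First I asked whether the charge sets that level, and the readings said no: at 32 h the south-west, north and south runs stood at 35.0%, 32.3% and 34.3% of their charges. At 6.4 h the south run held 3.09 times the north run's product on 3.00 times its charge, which I read as an order of 1.03 in starting material.

Next I asked whether product pushes back, and the north-east run showed no sign of it: charged with added product equal to 50.0% of its starting material, it gained 33.3% of that charge by 32 h, against 32.3% in the north run.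

So I treated the curve as a first-order lag, x = C(1 − e^(−t/τ)). Pooling the south-west, north and south runs gave shares of 18.0%, 30.5% and 33.9% at 6.4 h, 19 h and 32 h, nearly even steps of 12.8 h. The gaps shrank by a factor of 0.280 per step, so τ came to 10.1 h and C to 35.3%, my ceiling share, the fraction of the charge that the curve heads for as product. Taking first order out to 1.50 M, I expected the north-west run to hold 33.8% of its charge at 32 h.

The forecast gave an order of 1 and 34%, reading the flattening as “activity dying with time, independent of charge”.

The flask gave an order of 0.99 and 33.8%.

    starting material ⇌ intermediate (0.1811 /h, 4.140 /h)
    intermediate → product (0.7128 /h)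
    starting material → product (0.01415 /h)
    starting material → decomposed substrate (0.07668 /h)

In these equations my ceiling share reads as the product's part in a split between first-order exits of starting material, a selectivity: the reaction of starting material to decomposed substrate is the main reason the north-west run held 33.8% of its charge at 32 h. With that exit shut I took the product route to keep my read rate C/τ, 0.0351 /h, from which I reckoned 67.5% for the north-west flask; the run without that reaction gave 71.6%.

The numbers in the tables stem from a simulated flask for substances that don't exist.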